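**Plan**

1. Locants: C1 = quaternary ring-fusion C(CH3); C2 = CH(OAng) and C3 = CH2 of the five-membered ring; C4 = C(OH)(i-Pr); C5 = ring-fusion CH; C6 = CH(OAng), C7 = CH2, C8 = C(CH3)=, C9 = =CH, C10 = CH2 of the seven-membered ring.
2. Retrosynthetic cuts, in order: the two ester C–O bonds; the C6 oxygen, back to a C6=C7–C8=C9 diene; C4–isopropyl; C1–CH3; then C5–C1 and C5–C6 together, which returns the seven-membered ring to a benzene ring.
3. Enabling feature: C1, C10, C9, C8(CH3), C7 and C6 are the ipso, ortho, meta, para, meta and ortho carbons of a 4-methylphenyl ring, C2 is its benzylic carbinol carbon and C4–C5 is a diazomethyl ketone. Carbenoid C5 bonds to C1, closing the five-membered ring, and is thereby inserted into the arene (Buchner ring enlargement).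
4. Forward: aryl β-keto ester → (S)-carbinol → diazoketone → five- and seven-membered rings in one step → C1 methyl by cuprate → C4 isopropyl by Grignard addition → C6 oxygen by directed epoxidation, isomerisation and directed reduction → two angelates.
5. Stereochemistry: C2 by catalyst-controlled transfer hydrogenation, then relay: C1 (methyl anti to the C2 silyloxy group), C5 (protonation anti to the C1 methyl), C4 (attack anti to C1–CH3 and C5–C6), C6 (hydride delivered from the C4 hydroxyl).

Key step: step 5

Remark: the target is read as the trans-fused (1R,3S,3aR,8S,8aS)-octahydroazulene. With the C1 methyl taken as β, the C4 hydroxyl is β, and the C2 and C6 acyloxy groups, the C4 isopropyl group and the C5 hydrogen are α. Both esters are (Z)-2-methylbut-2-enoates (angelates).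

**Route**

Step 1
Reactants: 1 ethyl 3-(4-methylphenyl)-3-oxopropanoate
Product: 2 ethyl (3S)-3-hydroxy-3-(4-methylphenyl)propanoate
Conditions: RuCl[(S,S)-TsDPEN](p-cymene) (0.5 mol %), HCO2H/Et3N (5:2), 40 °C
Reagents that add atoms: none
Why: Noyori–Ikariya asymmetric transfer hydrogenation of an aryl ketone; the (S,S)-ligated ruthenium hydride should attack the same face as with acetophenone and set C2 as (S).

Step 2
Reactants: 2 ethyl (3S)-3-hydroxy-3-(4-methylphenyl)propanoate
Product: 3 ethyl (3S)-3-[(tert-butyldimethylsilyl)oxy]-3-(4-methylphenyl)propanoate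
Conditions: TBSCl, imidazole, DMF, 23 °C
Reagents that add atoms: tert-butyldimethylsilyl chloride, CC(C)(C)[Si](C)(C)Cl
Why: Imidazole-promoted silylation of the benzylic alcohol; TBS is chosen because its hindered, weakly basic oxygen should stay out of the carbenoid chemistry of step 5 and later steers the cuprate in step 6.

Step 3
Reactants: 3 ethyl (3S)-3-[(tert-butyldimethylsilyl)oxy]-3-(4-methylphenyl)propanoate
Product: 4 (3S)-3-[(tert-butyldimethylsilyl)oxy]-3-(4-methylphenyl)propanoic acid
Conditions: LiOH·H2O, THF/H2O, 0 to 23 °C; then 1 M HCl to pH 4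
Reagents that add atoms: lithium hydroxide, [Li+].[OH-]
Why: Ester saponification; a silanolate is a poor leaving group, so E1cB loss to the cinnamate should not compete at or below room temperature.

Step 4
Reactants: 4 (3S)-3-[(tert-butyldimethylsilyl)oxy]-3-(4-methylphenyl)propanoic acid
Product: 6 (4S)-4-[(tert-butyldimethylsilyl)oxy]-1-diazo-4-(4-methylphenyl)butan-2-one, via isobutyl carbonic mixed anhydride 5 (not isolated)
Conditions: i-BuOCOCl, Et3N, THF, -15 °C; then CH2N2 (Et2O), 0 to 23 °C
Reagents that add atoms: isobutyl chloroformate, CC(C)COC(=O)Cl (its atoms stay only in 5); diazomethane, C=[N+]=[N-]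
Why: Acylation of diazomethane by a mixed carbonic anhydride (first stage of an Arndt–Eistert sequence) brings in C5 under neutral conditions that spare the benzylic silyl ether.

Step 5
Reactants: 6 (4S)-4-[(tert-butyldimethylsilyl)oxy]-1-diazo-4-(4-methylphenyl)butan-2-one
Product: 9 (3S)-3-[(tert-butyldimethylsilyl)oxy]-6-methyl-3,4-dihydroazulen-1(2H)-one, via norcaradiene 7 (not isolated), via 8aH-cycloheptatrienone 8 (not isolated)
Conditions: Rh2(OAc)4 (0.5 mol %), CH2Cl2, reflux, slow addition of 6; then Et3N, 23 °C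
Reagents that add atoms: none
Why: The rhodium carbenoid formed from 6 by loss of N2 adds to the ipso–ortho π bond (C1–C6) of the tolyl ring to give norcaradiene 7, whose disrotatory 6π electrocyclic opening cleaves C1–C6 and leaves C5 inserted between C1 and C6 (intramolecular Buchner reaction). The closest known reaction type is the Rh2(OAc)4-mediated cyclisation of 1-diazo-4-arylbutan-2-ones to 3,4-dihydroazulen-1(2H)-ones, with an amine-induced shift of the ring-fusion hydrogen. The five-membered ring C1–C2–C3–C4–C5 closes by 5-exo attack of the carbenoid carbon C5 on C1, the cyclopropane C1–C5–C6 closes in the same concerted [2+1] addition, and the seven-membered ring arises by enlargement of the arene, not by a closure of its own. No stereocentre that survives is made here: the C5 centre of 8 is erased when Et3N moves its doubly allylic, α-keto hydrogen to C10 (reprotonation of the enolate at the terminus that puts C1=C5 in conjugation with the carbonyl), and C2 is not touched. The step needs arene addition to outrun capture of the carbenoid by the silyl ether oxygen, C–H insertion and carbene dimerisation; the five-atom reach to the ipso/ortho bond, the electron-rich para-substituted ring with two equivalent ortho positions, the hindered TBS oxygen, the absence of δ C–H bonds and slow addition should secure this. A base and not an acid is used for the hydrogen shift because acid would reopen 7 to a 2-tetralone, and a mild amine should keep β-elimination of the silanol slow.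

Step 6
Reactants: 9 (3S)-3-[(tert-butyldimethylsilyl)oxy]-6-methyl-3,4-dihydroazulen-1(2H)-one
Product: 11 (3S,3aR,8aR)-3-[(tert-butyldimethylsilyl)oxy]-3a,6-dimethyl-3,3a,4,8a-tetrahydroazulen-1(2H)-one, via lithium enolate 10 (not isolated)
Conditions: Me2CuLi (3 equiv; from MeLi and CuI), Et2O, -40 to 0 °C; then AcOH, THF, -78 °C
Reagents that add atoms: lithium dimethylcuprate, [Li+].C[Cu-]C
Why: Conjugate addition of a Gilman cuprate to a 4-silyloxycyclopent-2-enone is expected anti to the silyloxy group (as in three-component prostaglandin syntheses), which makes C1 quaternary with the methyl β, and kinetic α-protonation of the extended enolate at C5, anti to the pseudo-axial angular methyl and toward the staggered trans ring fusion, should set the C5 hydrogen α and keep the C6=C7–C8=C9 diene out of conjugation.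

Step 7
Reactants: 11 (3S,3aR,8aR)-3-[(tert-butyldimethylsilyl)oxy]-3a,6-dimethyl-3,3a,4,8a-tetrahydroazulen-1(2H)-one
Product: 12 (1R,3S,3aR,8aR)-3-[(tert-butyldimethylsilyl)oxy]-3a,6-dimethyl-1-(propan-2-yl)-1,2,3,3a,4,8a-hexahydroazulen-1-ol
Conditions: i-PrMgCl (2 equiv), LaCl3·2LiCl (1 equiv), THF, 0 °C
Reagents that add atoms: isopropylmagnesium chloride, CC(C)[Mg]Cl
Why: Lanthanide-promoted Grignard 1,2-addition, in which LaCl3·2LiCl activates the carbonyl and suppresses enolisation at the acidic C5–H and β-hydride reduction; attack on the α face, anti to the 1,3-related pseudo-axial C1 methyl and the vicinal C5–C6 bond, should set C4 with the hydroxyl β.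

Step 8
Reactants: 12 (1R,3S,3aR,8aR)-3-[(tert-butyldimethylsilyl)oxy]-3a,6-dimethyl-1-(propan-2-yl)-1,2,3,3a,4,8a-hexahydroazulen-1-ol
Product: 13 7,8-epoxide of 12 (azulene locants; oxirane at C6–C7 of the plan, oxygen on the β face, cis to the tertiary hydroxyl)
Conditions: VO(acac)2 (5 mol %), t-BuOOH (1.5 equiv), CH2Cl2, 0 to 23 °C
Reagents that add atoms: tert-butyl hydroperoxide, CC(C)(C)OO
Why: Hydroxyl-directed epoxidation (vanadium alkoxide delivery of the peroxide): the homoallylic C4 alkoxide should place the oxygen on the proximal C6=C7 bond, syn to itself, and leave the more substituted but remote C8=C9 bond alone; the two new stereocentres are erased in step 9.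

Step 9
Reactants: 13 7,8-epoxide of 12
Product: 14 (1R,3S,3aR,8aR)-3-[(tert-butyldimethylsilyl)oxy]-1-hydroxy-3a,6-dimethyl-1-(propan-2-yl)-2,3,3a,4,7,8a-hexahydroazulen-8(1H)-one
Conditions: Pd(PPh3)4 (5 mol %), THF, 23 to 40 °C
Reagents that add atoms: none
Why: Zerovalent-palladium isomerisation of a cyclic 1,3-diene monoepoxide: ionisation gives a π-allyl palladium alkoxide (C7–C9) with palladium anti to oxygen and therefore syn to the C6 hydrogen, and β-hydride elimination followed by α-protonation of the dienolate gives the C6 ketone with the alkene left at C8=C9.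

Step 10
Reactants: 14 (1R,3S,3aR,8aR)-3-[(tert-butyldimethylsilyl)oxy]-1-hydroxy-3a,6-dimethyl-1-(propan-2-yl)-2,3,3a,4,7,8a-hexahydroazulen-8(1H)-one
Product: 15 (1R,3S,3aR,8S,8aS)-3-[(tert-butyldimethylsilyl)oxy]-3a,6-dimethyl-1-(propan-2-yl)-1,2,3,3a,4,7,8,8a-octahydroazulene-1,8-diol
Conditions: Me4NBH(OAc)3 (5 equiv), MeCN/AcOH (1:1), -30 °C
Reagents that add atoms: none
Why: Evans–Saksena hydroxyl-directed reduction: acetoxy exchange puts boron on the β-oriented C4 oxygen and the hydride is passed through a chair six-membered transition state to the C6 carbonyl, giving the 1,3-anti diol, that is the α alcohol at C6.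

Step 11
Reactants: 15 (1R,3S,3aR,8S,8aS)-3-[(tert-butyldimethylsilyl)oxy]-3a,6-dimethyl-1-(propan-2-yl)-1,2,3,3a,4,7,8,8a-octahydroazulene-1,8-diol
Product: 16 (1R,3S,3aR,8S,8aS)-3a,6-dimethyl-1-(propan-2-yl)-1,2,3,3a,4,7,8,8a-octahydroazulene-1,3,8-triol
Conditions: TBAF (3 equiv), THF, 23 to 45 °C
Reagents that add atoms: none
Why: Fluoride-induced desilylation frees the C2 hydroxyl; the triol has no base-sensitive function left.

Step 12
Reactants: 16 (1R,3S,3aR,8S,8aS)-3a,6-dimethyl-1-(propan-2-yl)-1,2,3,3a,4,7,8,8a-octahydroazulene-1,3,8-triol; 17 angelic acid [(2Z)-2-methylbut-2-enoic acid]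
Product: 19 (1R,3S,3aR,8S,8aS)-1-hydroxy-3a,6-dimethyl-1-(propan-2-yl)-1,2,3,3a,4,7,8,8a-octahydroazulene-3,8-diyl bis[(2Z)-2-methylbut-2-enoate], via angeloyl trichlorobenzoyl anhydride 18 (not isolated)
Conditions: 17 (6 equiv), 2,4,6-trichlorobenzoyl chloride (6 equiv), Et3N, toluene, 23 °C; then 16, 80 °C
Reagents that add atoms: 2,4,6-trichlorobenzoyl chloride, O=C(Cl)c1c(Cl)cc(Cl)cc1Cl (its atoms stay only in 18)
Why: Acylation of both secondary hydroxyls by the preformed mixed anhydride of angelic acid with 2,4,6-trichlorobenzoic acid in hot toluene without a nucleophilic catalyst (Yamaguchi-type esterification), under which the (Z)-acyl group is expected to transfer without isomerisation to the tiglate while the hindered tertiary C4 hydroxyl should not react.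

**Compound list**

1 | ethyl 3-(4-methylphenyl)-3-oxopropanoate | CCOC(=O)CC(=O)c1ccc(C)cc1 | starting material
2 | ethyl (3S)-3-hydroxy-3-(4-methylphenyl)propanoate | Cc1ccc(cc1)[C@@H](O)CC(=O)OCC | intermediate
3 | ethyl (3S)-3-[(tert-butyldimethylsilyl)oxy]-3-(4-methylphenyl)propanoate | Cc1ccc(cc1)[C@@H](O[Si](C)(C)C(C)(C)C)CC(=O)OCC | intermediate
4 | (3S)-3-[(tert-butyldimethylsilyl)oxy]-3-(4-methylphenyl)propanoic acid | Cc1ccc(cc1)[C@@H](O[Si](C)(C)C(C)(C)C)CC(=O)O | intermediate
5 | (3S)-3-[(tert-butyldimethylsilyl)oxy]-3-(4-methylphenyl)propanoic isobutyl carbonic anhydride (not isolated) | Cc1ccc(cc1)[C@@H](O[Si](C)(C)C(C)(C)C)CC(=O)OC(=O)OCC(C)C | intermediate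
6 | (4S)-4-[(tert-butyldimethylsilyl)oxy]-1-diazo-4-(4-methylphenyl)butan-2-one | Cc1ccc(cc1)[C@@H](O[Si](C)(C)C(C)(C)C)CC(=O)C=[N+]=[N-] | intermediate
7 | norcaradiene: cyclopropane C1–C5–C6 fused to the 3-silyloxycyclopentanone and to a 4-methylcyclohexa-2,4-diene, both ring-fusion faces, C2 (S) (not isolated) | O=C1C[C@H](O[Si](C)(C)C(C)(C)C)C23C=CC(C)=CC2C13 | intermediate
8 | (3S)-3-[(tert-butyldimethylsilyl)oxy]-6-methyl-3,8a-dihydroazulen-1(2H)-one, both C8a epimers (not isolated) | O=C1C[C@H](O[Si](C)(C)C(C)(C)C)C2=CC=C(C)C=CC12 | intermediate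
9 | (3S)-3-[(tert-butyldimethylsilyl)oxy]-6-methyl-3,4-dihydroazulen-1(2H)-one | O=C1C[C@H](O[Si](C)(C)C(C)(C)C)C2=C1C=CC(C)=CC2 | intermediate
10 | lithium (3S,3aR)-3-[(tert-butyldimethylsilyl)oxy]-3a,6-dimethyl-2,3,3a,4-tetrahydroazulen-1-olate (not isolated) | [Li+].[O-]C1=C2C=CC(C)=CC[C@@]2(C)[C@@H](O[Si](C)(C)C(C)(C)C)C1 | intermediate
11 | (3S,3aR,8aR)-3-[(tert-butyldimethylsilyl)oxy]-3a,6-dimethyl-3,3a,4,8a-tetrahydroazulen-1(2H)-one (trans-fused) | C1=CC(C)=CC[C@@]2(C)[C@@H](O[Si](C)(C)C(C)(C)C)CC(=O)[C@H]12 | intermediate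
12 | (1R,3S,3aR,8aR)-3-[(tert-butyldimethylsilyl)oxy]-3a,6-dimethyl-1-(propan-2-yl)-1,2,3,3a,4,8a-hexahydroazulen-1-ol | C1=CC(C)=CC[C@@]2(C)[C@@H](O[Si](C)(C)C(C)(C)C)C[C@@](O)(C(C)C)[C@H]12 | intermediate
13 | 7,8-epoxide of 12, oxirane oxygen β (cis to the tertiary hydroxyl) | [C@H]13O[C@@H]3C(C)=CC[C@@]2(C)[C@@H](O[Si](C)(C)C(C)(C)C)C[C@@](O)(C(C)C)[C@H]12 | intermediate
14 | (1R,3S,3aR,8aR)-3-[(tert-butyldimethylsilyl)oxy]-1-hydroxy-3a,6-dimethyl-1-(propan-2-yl)-2,3,3a,4,7,8a-hexahydroazulen-8(1H)-one | O=C1CC(C)=CC[C@@]2(C)[C@@H](O[Si](C)(C)C(C)(C)C)C[C@@](O)(C(C)C)[C@H]12 | intermediate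
15 | (1R,3S,3aR,8S,8aS)-3-[(tert-butyldimethylsilyl)oxy]-3a,6-dimethyl-1-(propan-2-yl)-1,2,3,3a,4,7,8,8a-octahydroazulene-1,8-diol | O[C@H]1CC(C)=CC[C@@]2(C)[C@@H](O[Si](C)(C)C(C)(C)C)C[C@@](O)(C(C)C)[C@H]12 | intermediate
16 | (1R,3S,3aR,8S,8aS)-3a,6-dimethyl-1-(propan-2-yl)-1,2,3,3a,4,7,8,8a-octahydroazulene-1,3,8-triol | O[C@H]1CC(C)=CC[C@@]2(C)[C@@H](O)C[C@@](O)(C(C)C)[C@H]12 | intermediate
17 | angelic acid, (2Z)-2-methylbut-2-enoic acid | C/C=C(/C)C(=O)O | starting material
18 | (2Z)-2-methylbut-2-enoic 2,4,6-trichlorobenzoic anhydride (not isolated) | C/C=C(/C)C(=O)OC(=O)c1c(Cl)cc(Cl)cc1Cl | intermediate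
19 | (1R,3S,3aR,8S,8aS)-1-hydroxy-3a,6-dimethyl-1-(propan-2-yl)-1,2,3,3a,4,7,8,8a-octahydroazulene-3,8-diyl bis[(2Z)-2-methylbut-2-enoate] | C/C=C(/C)C(=O)O[C@H]1CC(C)=CC[C@@]2(C)[C@@H](OC(=O)/C(C)=C\C)C[C@@](O)(C(C)C)[C@H]12 | target

**Step count and risks**

Total step count: 12. Longest linear sequence: 12 steps (1 to 19).

Steps judged most likely to fail:

Step 6. The enolate 10 may take up its proton on the β face (cis ring fusion) or at C7 or C9 (conjugated isomers), because the C1 methyl and the C10 methylene flank C5 almost symmetrically. The fallback replaces substrate control by catalyst control. It sets out from 9: after the same cuprate addition, enolate 10 is trapped with allyl chloroformate to give the isolable allyl (3S,3aR)-3-[(tert-butyldimethylsilyl)oxy]-3a,6-dimethyl-2,3,3a,4-tetrahydroazulen-1-yl carbonate F1. Decarboxylative protonation of F1 (Pd(OAc)2, t-Bu-PHOX of the hand that matches the α face, Meldrum's acid as proton donor, dioxane, 40 °C) generates a ligand-bound palladium enolate, and the chiral ligand should then decide the face at which C5 is protonated. The fallback returns to the route at 11.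

Step 9. The π-allyl palladium intermediate may be captured by the neighbouring tertiary hydroxyl (bridged ether), or a proton shift may move the alkene into conjugation with the new ketone. The fallback separates reduction and oxidation. It sets out from 13: palladium-catalysed formate hydrogenolysis (Pd2(dba)3, n-Bu3P, HCO2H, Et3N, THF), in which hydride is delivered to C7 of the π-allyl complex faster than the hindered alcohol can attack, should give the homoallylic alcohol (1R,3S,3aR,8R,8aS)-3-[(tert-butyldimethylsilyl)oxy]-3a,6-dimethyl-1-(propan-2-yl)-1,2,3,3a,4,7,8,8a-octahydroazulene-1,8-diol F2 (the C6 epimer of 15). Buffered oxidation of F2 with Dess–Martin periodinane (NaHCO3, CH2Cl2, 0 °C) returns to the route at 14.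

Step 12. Two hindered secondary alcohols may acylate incompletely, and the angeloyl group may isomerise from Z to E during a forced acylation. The fallback builds the Z alkenes on the molecule instead of transferring them. It sets out from 16: esterification with 2-[bis(2,2,2-trifluoroethoxy)phosphoryl]propanoic acid (DCC, DMAP, CH2Cl2) gives the bis{2-[bis(2,2,2-trifluoroethoxy)phosphoryl]propanoate} F3. A twofold Still–Gennari olefination of F3 (KHMDS, 18-crown-6, THF, -78 °C, then acetaldehyde) should give both (Z)-2-methylbut-2-enoates under kinetic control and returns to the route at 19.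

**Further compounds**

F1 | step 6 | allyl (3S,3aR)-3-[(tert-butyldimethylsilyl)oxy]-3a,6-dimethyl-2,3,3a,4-tetrahydroazulen-1-yl carbonate | C=CCOC(=O)OC1=C2C=CC(C)=CC[C@@]2(C)[C@@H](O[Si](C)(C)C(C)(C)C)C1
F2 | step 9 | (1R,3S,3aR,8R,8aS)-3-[(tert-butyldimethylsilyl)oxy]-3a,6-dimethyl-1-(propan-2-yl)-1,2,3,3a,4,7,8,8a-octahydroazulene-1,8-diol | O[C@@H]1CC(C)=CC[C@@]2(C)[C@@H](O[Si](C)(C)C(C)(C)C)C[C@@](O)(C(C)C)[C@H]12
F3 | step 12 | (1R,3S,3aR,8S,8aS)-1-hydroxy-3a,6-dimethyl-1-(propan-2-yl)-1,2,3,3a,4,7,8,8a-octahydroazulene-3,8-diyl bis{2-[bis(2,2,2-trifluoroethoxy)phosphoryl]propanoate} | CC(C(=O)O[C@H]1CC(C)=CC[C@@]2(C)[C@@H](OC(=O)C(C)P(=O)(OCC(F)(F)F)OCC(F)(F)F)C[C@@](O)(C(C)C)[C@H]12)P(=O)(OCC(F)(F)F)OCC(F)(F)F
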